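**Assumption:** (2Z,6E)-farnesol (CAS 3790-71-4) is taken as purchasable in isomerically pure form from specialty suppliers; if not, it adds two steps from (E)-geranylacetone (HWE olefination, separation of the 2Z ester, DIBAL-H).

The target as drawn is (2R,3R): the 3-OH is trans to the 2-methyl and cis to the side chain. The route has not been run; conditions and selectivities are predictions from close precedent.

## Retrosynthetic overview

1. Acid 8 comes from methyl ester 7 by saponification.
2. The chroman (the only ring in the target, formed last) comes from 6-endo, anti opening of a cis-trisubstituted (2R,3S)-epoxide by the ortho phenol oxygen. This inverts the tertiary carbon to give C2 (R) and leaves the carbinol carbon untouched as C3 (R).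
3. The Ar–CH2 bond comes from Cu-catalysed coupling of an ester-bearing aryl Grignard (from methyl 4-hydroxy-3-iodobenzoate, phenol masked as an EE acetal) with the epoxy triflate.
4. The oxirane (first ring formed) and both stereocentres come from one Sharpless epoxidation of (2Z,6E)-farnesol with D-(−)-DET.
5. The 2Z geometry is required: anti O/O addition across a 2E olefin would give the C2/C3 cis-Me/OH diastereomer instead.

## Route

**Step 1**
Reactants: 1, methyl 4-hydroxy-3-iodobenzoate
Product: 2, methyl 4-(1-ethoxyethoxy)-3-iodobenzoate (racemic at the acetal carbon; the group is removed later)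
Conditions: ethyl vinyl ether (3 equiv), PPTS (5 mol %), CH2Cl2, 0 °C → rt; Et3N quench
Reagents that add atoms: ethyl vinyl ether, C=COCC
Why: Acid-catalysed addition of the phenol to the enol ether (acetalisation) gives an EE ether that is inert to Grignard reagents but falls off under the mild acid used in Step 5.

**Step 2**
Reactants: 3, (2Z,6E)-farnesol
Product: 4, [(2R,3S)-3-[(3E)-4,8-dimethylnona-3,7-dien-1-yl]-3-methyloxiran-2-yl]methanol (cis-epoxide: side chain cis to CH2OH)
Conditions: Ti(OiPr)4 (10 mol %), D-(−)-DET (12 mol %), t-BuOOH (2 equiv, decane), 4 Å MS, CH2Cl2, −25 °C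
Reagents that add atoms: tert-butyl hydroperoxide, CC(C)(C)OO
Why: Katsuki–Sharpless asymmetric epoxidation is hydroxyl-directed, so only the 2,3-alkene reacts; D-(−)-tartrate gives the 2R series (mirror of nerol + L-(+)-DET → 2S,3R), and the Z geometry fixes C3 as S (about 90–94 % ee expected, as for nerol).

**Step 3**
Reactants: 4
Product: 5, [(2R,3S)-3-[(3E)-4,8-dimethylnona-3,7-dien-1-yl]-3-methyloxiran-2-yl]methyl trifluoromethanesulfonate
Conditions: Tf2O (1.1 equiv), 2,6-lutidine (1.5 equiv), CH2Cl2, −78 °C, 15 min; cold pentane, filter, use at once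
Reagents that add atoms: triflic anhydride, FC(F)(F)S(=O)(=O)OS(=O)(=O)C(F)(F)F
Why: O-sulfonylation of the primary alcohol at low temperature breaks no bond at either stereocentre and gives an electrophile reactive enough to couple below −30 °C.

**Step 4**
Reactants: 2 (1.5 equiv) and 5 (1.0 equiv)
Product: 6, methyl 3-{[(2R,3S)-3-[(3E)-4,8-dimethylnona-3,7-dien-1-yl]-3-methyloxiran-2-yl]methyl}-4-(1-ethoxyethoxy)benzoate
Conditions: 2, i-PrMgCl (1.45 equiv), THF, −40 °C, 45 min; CuBr·SMe2 (10 mol %); then 5, −78 → −30 °C; aq NH4Cl/NH3
Reagents that add atoms: none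
Why: Knochel I/Mg exchange (chelation-assisted by the ortho acetal) tolerates the ester below −30 °C, and Cu-catalysed sp2–sp3 coupling displaces the primary triflate faster than the hindered epoxide is attacked; C1 is not stereogenic, so both epoxide centres are retained.

**Step 5**
Reactants: 6
Product: 7, methyl (2R,3R)-2-[(3E)-4,8-dimethylnona-3,7-dien-1-yl]-3-hydroxy-2-methyl-3,4-dihydro-2H-chromene-6-carboxylate
Conditions: CSA (10 mol %), MeOH (5 equiv), CH2Cl2, 0 °C; Et3N quench
Reagents that add atoms: none (the EE group leaves as acetaldehyde ethyl methyl acetal)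
Why: Acid cleaves the aryl acetal and the phenolic oxygen opens the protonated epoxide at the tertiary carbon (6-endo, Markovnikov, anti) with inversion, converting epoxide C3 (S) into chroman C2 (R); the other epoxide C–O bond is not broken and becomes the C3 (R) carbinol.

**Step 6**
Reactants: 7
Product: 8, (2R,3R)-2-[(3E)-4,8-dimethylnona-3,7-dien-1-yl]-3-hydroxy-2-methylchromane-6-carboxylic acid
Conditions: LiOH·H2O (5 equiv), THF/MeOH/H2O 3:1:1, rt → 40 °C; then 10 % citric acid to pH 4
Reagents that add atoms: lithium hydroxide, [Li+].[OH-]; water, O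
Why: Ester saponification (BAc2); neither stereocentre is epimerisable under base, and the alkenes and tertiary aryl ether survive the mild acidification.

## Compound list

1 | methyl 4-hydroxy-3-iodobenzoate | COC(=O)c1ccc(O)c(I)c1 | starting material
2 | methyl 4-(1-ethoxyethoxy)-3-iodobenzoate | CCOC(C)Oc1ccc(C(=O)OC)cc1I | intermediate
3 | (2Z,6E)-farnesol | CC(C)=CCC/C(C)=C/CC/C(C)=C\CO | starting material
4 | (2R,3S)-2,3-epoxy-(6E)-farnesol (cis-epoxy alcohol) | CC(C)=CCC/C(C)=C/CC[C@]1(C)O[C@@H]1CO | intermediate
5 | (2R,3S)-epoxy triflate of 4 | CC(C)=CCC/C(C)=C/CC[C@]1(C)O[C@@H]1COS(=O)(=O)C(F)(F)F | intermediate (not stored)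
6 | methyl 3-[(2R,3S)-epoxyfarnesyl]-4-(1-ethoxyethoxy)benzoate | CC(C)=CCC/C(C)=C/CC[C@]1(C)O[C@@H]1Cc2cc(C(=O)OC)ccc2OC(C)OCC | intermediate
7 | methyl ester of the target, (2R,3R) | CC(C)=CCC/C(C)=C/CC[C@@]1(C)Oc2ccc(C(=O)OC)cc2C[C@H]1O | intermediate
8 | (2R,3R)-2-[(3E)-4,8-dimethylnona-3,7-dien-1-yl]-3-hydroxy-2-methylchromane-6-carboxylic acid | CC(C)=CCC/C(C)=C/CC[C@@]1(C)Oc2ccc(C(=O)O)cc2C[C@H]1O | target

## Summary

Total steps: 6. Longest linear sequence: 5 (3 → 4 → 5 → 6 → 7 → 8).

Steps most likely to fail, with fallbacks:

1. **Step 3 (epoxy triflate too labile; epoxide-oxygen participation or decomposition).** Fallback: avoid a sulfonate electrophile. Oxidise 4 to the epoxy aldehyde (Parikh–Doering), add the aryl Grignard from 2, acid-cyclise to the chroman-3,4-diol, and remove the benzylic C4–OH by ionic hydrogenation (Et3SiH/BF3·OEt2, −78 °C).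
2. **Step 4 (ester-bearing aryl Grignard is a sluggish partner; halide displacement of triflate or epoxide opening may compete).** Fallback: use an ester-free aryl partner. Take EE-protected 4-bromo-2-iodophenol, do selective I/Mg exchange, form the stoichiometric cuprate and couple it with the isolable epoxy tosylate. Cyclise as in Step 5, then install CO2H last by Br/Li exchange and CO2 quench, which replaces the saponification.
3. **Step 5 (5-exo closure to the dihydrobenzofuran, SN1 leakage at the tertiary carbon, or methanolysis before the phenol is released).** Fallback: switch to the better-behaved trans-epoxide series. (2E,6E)-Farnesol with L-(+)-DET gives the (2S,3S)-epoxide, and the same sequence gives the (2R,3S)-chromanol (the C3 epimer). Invert C3 by Mitsunobu reaction (p-nitrobenzoic acid, DIAD, PPh3); the final LiOH step then cleaves both esters. This also removes the dependence on (2Z,6E)-farnesol, at the cost of one step and a hindered Mitsunobu reaction.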